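## Retrosynthetic overview

1. Target ⇐ acylation of O9 in triol 22 ⇐ trans-diaxial opening of the 7α,8α-epoxide 20 by isopropenyl (sets C7 and C8) ⇐ 9α-OH-directed epoxidation of Δ7 and 2α-OH-directed hydrogenation of C4=CH2 (sets C4) on the bicyclic allylic alcohol 17.
2. 17 ⇐ one cationic bicyclization of the acyclic (2Z,5E)-dienal 15: ring B closes first (C9–C10), ring A second (C4–C5); C5, C9, C10 and the trans ring fusion arise together.
3. Enabling feature: the oxygen-bearing C9 lies next to C8=C7 (a Z-enal, i.e. an oxyallyl cation), and the ring-fusion CH C10 lies next to the methyl-bearing quaternary C5. An E-trisubstituted C5=C10 alkene therefore attacks C9 through C10 and leaves a tertiary cation on C5. O2 and C4 of ring A are 1,3-related and are tied in a temporary O–Si–C(=CH2) ring (vinylsilane terminator) that passes on the only pre-set stereocentre, C2.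
4. 15 ⇐ (R)-epichlorohydrin + isobutenyl Grignard + acetylide + iPr2SiHCl (C1–C5, C10), allylic oxidation, propargyl alcohol (C7–C9), semihydrogenation, MnO2.

Key step: step 9

Remark: ring carbons are numbered C1–C10 as in eremophilanes (C2 CHOH, C4 CHCH3, C5 quaternary C, C7 C-isopropenyl, C8 CHOH, C9 CH-ester, C10 ring-fusion CH); β is the face of the C5 methyl, α that of H-10; acyclic precursors carry the same atom numbers; compounds 1, 2, 5, 7, 12, 21 and 23 are assumed to be purchased.

## Route

Step 1
Reactants: 1 (R)-epichlorohydrin; 2 2-methylprop-1-en-1-ylmagnesium bromide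
Product: 4 (R)-2-(3-methylbut-2-en-1-yl)oxirane, via chlorohydrin 3 (not isolated)
Conditions: CuI (10 mol %), THF, −40 °C; H2O; then powdered NaOH, Et2O, rt
Reagents that add atoms: none
Why: Copper-catalysed Grignard opening of the terminal epoxide carbon (SN2, stereocentre untouched) should give the chlorohydrin, which base closes to the new epoxide by intramolecular Williamson displacement of chloride, so C2 keeps the configuration of 1.

Step 2
Reactants: 4 (R)-2-(3-methylbut-2-en-1-yl)oxirane; 5 lithium acetylide–ethylenediamine complex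
Product: 6 (R)-7-methyloct-6-en-1-yn-4-ol
Conditions: DMSO, rt; H2O
Reagents that add atoms: none
Why: SN2 alkynylation of the epoxide at its CH2 carbon should give the homopropargylic alcohol without touching C2.

Step 3
Reactants: 6 (R)-7-methyloct-6-en-1-yn-4-ol; 7 chlorodiisopropylsilane
Product: 9 (R)-2,2-diisopropyl-3-methylene-5-(3-methylbut-2-en-1-yl)-1,2-oxasilolane, via silyl ether 8 (not isolated)
Conditions: Et3N, DMAP (cat.), CH2Cl2, 0 °C; filter; then Pt(dvds) (Karstedt catalyst, 0.5 mol %), THF, rt → 50 °C
Reagents that add atoms: none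
Why: O-silylation followed by platinum-catalysed intramolecular syn-hydrosilylation in the 5-exo-dig mode should place silicon on the internal alkyne carbon and give the cyclic α-silyl vinyl unit (exocyclic CH2), the trisubstituted alkene being inert.

Step 4
Reactants: 9 (R)-2,2-diisopropyl-3-methylene-5-(3-methylbut-2-en-1-yl)-1,2-oxasilolane
Product: 10 (E)-4-[(5R)-2,2-diisopropyl-3-methylene-1,2-oxasilolan-5-yl]-2-methylbut-2-en-1-ol
Conditions: SeO2 (0.3 equiv), t-BuOOH (in decane), salicylic acid (cat.), CH2Cl2, 0 °C → rt, stopped before full conversion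
Reagents that add atoms: tert-butyl hydroperoxide, CC(C)(C)OO (oxygen, passed on through catalytic selenium dioxide, O=[Se]=O)
Why: Selenium dioxide allylic oxidation (ene reaction, then [2,3]-sigmatropic shift) attacks the electron-rich trisubstituted alkene at its (E)-methyl group, so the E-allylic alcohol should form while the hindered 1,1-disubstituted vinylsilane reacts more slowly.

Step 5
Reactants: 10 (E)-allylic alcohol
Product: 11 (5R)-5-[(E)-4-bromo-3-methylbut-2-en-1-yl]-2,2-diisopropyl-3-methylene-1,2-oxasilolane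
Conditions: CBr4, PPh3, CH2Cl2, −20 → 0 °C
Reagents that add atoms: carbon tetrabromide, BrC(Br)(Br)Br
Why: The Appel reaction should convert the primary allylic alcohol into the bromide under neutral conditions that leave the E-alkene and the Si–O ring intact.

Step 6
Reactants: 11 allylic bromide; 12 prop-2-yn-1-ol
Product: 13 (E)-7-[(5R)-2,2-diisopropyl-3-methylene-1,2-oxasilolan-5-yl]-5-methylhept-5-en-2-yn-1-ol
Conditions: CuI (20 mol %), Bu4NI (cat.), K2CO3, DMF, rt
Reagents that add atoms: none
Why: The copper(I) acetylide of the terminal alkyne should displace the primary allylic bromide at CH2 (copper-mediated alkyne–allyl halide coupling), giving the skipped enyne with the E-alkene unchanged.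

Step 7
Reactants: 13 enynol
Product: 14 (2Z,5E)-7-[(5R)-2,2-diisopropyl-3-methylene-1,2-oxasilolan-5-yl]-5-methylhepta-2,5-dien-1-ol
Conditions: H2 (1 atm), Lindlar catalyst, quinoline, EtOAc, rt
Reagents that add atoms: none
Why: Lindlar semihydrogenation adds H2 syn to the alkyne only, so the Z-C7=C8 alkene should form while the trisubstituted alkene and the hindered vinylsilane stay.

Step 8
Reactants: 14 (2Z,5E)-dienol
Product: 15 (2Z,5E)-7-[(5R)-2,2-diisopropyl-3-methylene-1,2-oxasilolan-5-yl]-5-methylhepta-2,5-dienal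
Conditions: activated MnO2, CH2Cl2, 0 °C → rt; used at once
Reagents that add atoms: none
Why: Manganese dioxide oxidation of an allylic alcohol is neutral and heterogeneous and should give the enal with the Z geometry retained (as in nerol to neral).

Step 9
Reactants: 15 (2Z,5E)-dienal
Product: 17 2α-[diisopropyl(methyl)silyloxy]-5β-methyl-4-methylene-10αH-octal-7-en-9α-ol (trans-fused), via chlorosilyl ether 16 (not isolated)
Conditions: Me2AlCl (2 equiv), CH2Cl2, −78 → −40 °C; then MeMgBr, −78 → 0 °C; H2O
Reagents that add atoms: methylmagnesium bromide, C[Mg]Br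
Why: Proposed new method: the Me2AlCl-complexed Z-enal (an O-metalated oxyallyl cation) is attacked at C9 by C10 of the E-trisubstituted C5=C10 alkene (Markovnikov, tertiary cation at C5), and this cation is taken ipso by the tethered vinylsilane carbon C4, silicon leaving as Si–Cl to give C4=CH2; the closest known reactions are aldehyde- and acetal-initiated cation–olefin polycyclizations with vinylsilane termination and the Prins/carbonyl-ene closure of Z-enals such as neral to isopiperitenol. Ring B closes 6-endo-trig on the C5=C10 alkene with the Z-C7=C8 bond ending inside the ring, and ring A closes 6-exo-trig on the vinylsilane. C10 and C5 are set by anti addition across the E-alkene through a chair–chair array (Stork–Eschenmoser), which gives the trans fusion with H-10 anti to the C5 methyl. C9 is set by the s-trans enal, whose oxygen points outward and ends pseudo-equatorial (9α). The absolute sense comes from C2, because the O–Si–C4 ring can persist only if O2 and Si are 1,3-diaxial on the forming ring A (bicyclo[3.2.1]-like transition state), which puts O2 axial on the face opposite the C5 methyl (2α). The step needs C10 rather than C5 to attack, the Z geometry to survive and the C5 cation to be trapped before it loses a proton, and the methyl on C5, the low temperature with a proton-scavenging Lewis acid and the intramolecular silane should secure these.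

Step 10
Reactants: 17 bicyclic allylic alcohol
Product: 18 7α,8α-epoxy-2α-[diisopropyl(methyl)silyloxy]-5β-methyl-4-methylene-10αH-decalin-9α-ol
Conditions: VO(acac)2 (5 mol %), t-BuOOH, CH2Cl2, 0 °C → rt
Reagents that add atoms: tert-butyl hydroperoxide, CC(C)(C)OO
Why: Vanadium-catalysed hydroxyl-directed epoxidation should deliver oxygen to Δ7 on the face of the allylic 9α-OH (also the face away from the axial C5 methyl), while the exocyclic alkene, which has no free hydroxyl nearby, is left alone.

Step 11
Reactants: 18 epoxy alcohol silyl ether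
Product: 19 7α,8α-epoxy-5β-methyl-4-methylene-10αH-decalin-2α,9α-diol
Conditions: TBAF, THF, rt
Reagents that add atoms: none
Why: Fluoride-induced desilylation should free the 2α-hydroxyl without affecting the epoxide.

Step 12
Reactants: 19 epoxy diol
Product: 20 7α,8α-epoxy-4β,5β-dimethyl-10αH-decalin-2α,9α-diol
Conditions: H2 (1 atm), [Ir(cod)(PCy3)(py)]PF6 (5 mol %), CH2Cl2, rt
Reagents that add atoms: none
Why: In this hydroxyl-directed hydrogenation the axial homoallylic 2α-OH binds iridium and H2 should be delivered to the α face of C4=CH2, which is also the face opposite the axial C5 methyl, so the new methyl is 4β (equatorial).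

Step 13
Reactants: 20 epoxy diol; 21 isopropenylmagnesium bromide (5 equiv)
Product: 22 7β-isopropenyl-4β,5β-dimethyl-10αH-decalin-2α,8α,9α-triol
Conditions: CuI (20 mol %), THF, −30 → 0 °C; H2O
Reagents that add atoms: none
Why: Copper-catalysed Grignard opening of the rigid epoxide should follow the trans-diaxial (Fürst–Plattner) course, attack at C7 from the β face giving axial 7β-isopropenyl and axial 8α-OH, whereas attack at C8 would need a twist-boat and is next to the C9 alkoxide.

Step 14
Reactants: 23 ethyl pent-2-ynoate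
Product: 24 ethyl (Z)-3-methylpent-2-enoate
Conditions: Me2CuLi (from MeLi and CuI), THF, −78 °C; MeOH, −78 °C
Reagents that add atoms: lithium dimethylcuprate, [Li+].C[Cu-]C
Why: Syn-carbocupration of the ynoate and protonation with retention at low temperature place the new methyl cis to H, so the ethyl group is cis to the ester (Z).

Step 15
Reactants: 24 ethyl (Z)-3-methylpent-2-enoate
Product: 25 (Z)-3-methylpent-2-enoic acid
Conditions: LiOH, THF–H2O, rt; then aq. HCl
Reagents that add atoms: lithium hydroxide, [Li+].[OH-]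
Why: Saponification should give the acid without touching the trisubstituted alkene geometry.

Step 16
Reactants: 22 triol; 25 (Z)-3-methylpent-2-enoic acid
Product: 28 9α-O-[(Z)-3-methylpent-2-enoyl] ester of triol 22 (target), via stannylene acetal 26 (not isolated), via acid chloride 27 (not isolated)
Conditions: 22 with Bu2SnO, toluene, reflux (−H2O); 25 with 1-chloro-N,N,2-trimethylprop-1-en-1-amine, CH2Cl2, 0 °C; combine at 0 °C; H2O
Reagents that add atoms: none
Why: Dibutylstannylene acetal formation on the cis-8,9-diol activates its equatorial oxygen (O9), so the acid chloride, made under neutral conditions that should not scramble the Z geometry, acylates O9 while the axial 8-OH and the isolated axial 2-OH stay free.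

## Compound list

1 | (R)-epichlorohydrin | ClC[C@H]1CO1 | starting material
2 | 2-methylprop-1-en-1-ylmagnesium bromide | CC(C)=C[Mg]Br | starting material
3 | (R)-1-chloro-5-methylhex-4-en-2-ol | ClC[C@H](O)CC=C(C)C | intermediate
4 | (R)-2-(3-methylbut-2-en-1-yl)oxirane | CC(C)=CC[C@@H]1CO1 | intermediate
5 | lithium acetylide–ethylenediamine complex | [Li+].[C-]#C.NCCN | starting material
6 | (R)-7-methyloct-6-en-1-yn-4-ol | C#CC[C@H](O)CC=C(C)C | intermediate
7 | chlorodiisopropylsilane | CC(C)[SiH](Cl)C(C)C | starting material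
8 | (R)-diisopropyl[(7-methyloct-6-en-1-yn-4-yl)oxy]silane | C#CC[C@H](O[SiH](C(C)C)C(C)C)CC=C(C)C | intermediate
9 | (R)-2,2-diisopropyl-3-methylene-5-(3-methylbut-2-en-1-yl)-1,2-oxasilolane | CC(C)=CC[C@@H]1CC(=C)[Si](C(C)C)(C(C)C)O1 | intermediate
10 | (E)-4-[(5R)-2,2-diisopropyl-3-methylene-1,2-oxasilolan-5-yl]-2-methylbut-2-en-1-ol | OC/C(C)=C/C[C@@H]1CC(=C)[Si](C(C)C)(C(C)C)O1 | intermediate
11 | (5R)-5-[(E)-4-bromo-3-methylbut-2-en-1-yl]-2,2-diisopropyl-3-methylene-1,2-oxasilolane | BrC/C(C)=C/C[C@@H]1CC(=C)[Si](C(C)C)(C(C)C)O1 | intermediate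
12 | prop-2-yn-1-ol | C#CCO | starting material
13 | (E)-7-[(5R)-2,2-diisopropyl-3-methylene-1,2-oxasilolan-5-yl]-5-methylhept-5-en-2-yn-1-ol | OCC#CC/C(C)=C/C[C@@H]1CC(=C)[Si](C(C)C)(C(C)C)O1 | intermediate
14 | (2Z,5E)-7-[(5R)-2,2-diisopropyl-3-methylene-1,2-oxasilolan-5-yl]-5-methylhepta-2,5-dien-1-ol | OC/C=C\C/C(C)=C/C[C@@H]1CC(=C)[Si](C(C)C)(C(C)C)O1 | intermediate
15 | (2Z,5E)-7-[(5R)-2,2-diisopropyl-3-methylene-1,2-oxasilolan-5-yl]-5-methylhepta-2,5-dienal | O=C/C=C\C/C(C)=C/C[C@@H]1CC(=C)[Si](C(C)C)(C(C)C)O1 | intermediate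
16 | 2α-[chloro(diisopropyl)silyloxy]-5β-methyl-4-methylene-10αH-octal-7-en-9α-ol (O9 held as aluminium alkoxide in the flask) | C=C1C[C@H](O[Si](Cl)(C(C)C)C(C)C)C[C@H]2[C@H](O)C=CC[C@]12C | intermediate
17 | 2α-[diisopropyl(methyl)silyloxy]-5β-methyl-4-methylene-10αH-octal-7-en-9α-ol | C=C1C[C@H](O[Si](C)(C(C)C)C(C)C)C[C@H]2[C@H](O)C=CC[C@]12C | intermediate
18 | 7α,8α-epoxy-2α-[diisopropyl(methyl)silyloxy]-5β-methyl-4-methylene-10αH-decalin-9α-ol | C=C1C[C@H](O[Si](C)(C(C)C)C(C)C)C[C@H]2[C@H](O)[C@@H]3O[C@@H]3C[C@]12C | intermediate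
19 | 7α,8α-epoxy-5β-methyl-4-methylene-10αH-decalin-2α,9α-diol | C=C1C[C@H](O)C[C@H]2[C@H](O)[C@@H]3O[C@@H]3C[C@]12C | intermediate
20 | 7α,8α-epoxy-4β,5β-dimethyl-10αH-decalin-2α,9α-diol | C[C@H]1C[C@H](O)C[C@H]2[C@H](O)[C@@H]3O[C@@H]3C[C@]12C | intermediate
21 | isopropenylmagnesium bromide | CC(=C)[Mg]Br | starting material
22 | 7β-isopropenyl-4β,5β-dimethyl-10αH-decalin-2α,8α,9α-triol | C=C(C)[C@H]1C[C@]2(C)[C@@H](C)C[C@H](O)C[C@H]2[C@H](O)[C@@H]1O | intermediate
23 | ethyl pent-2-ynoate | CCC#CC(=O)OCC | starting material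
24 | ethyl (Z)-3-methylpent-2-enoate | CCOC(=O)/C=C(/C)CC | intermediate
25 | (Z)-3-methylpent-2-enoic acid | OC(=O)/C=C(/C)CC | intermediate
26 | 8α,9α-O-dibutylstannylene acetal of 22 | C=C(C)[C@H]1C[C@]2(C)[C@@H](C)C[C@H](O)C[C@H]2[C@@H]3O[Sn](CCCC)(CCCC)O[C@H]13 | intermediate
27 | (Z)-3-methylpent-2-enoyl chloride | O=C(Cl)/C=C(/C)CC | intermediate
28 | 7β-isopropenyl-4β,5β-dimethyl-10αH-decalin-2α,8α-diol 9α-[(Z)-3-methylpent-2-enoate] (CNP0129603.1) | C=C(C)[C@H]1C[C@]2(C)[C@@H](C)C[C@H](O)C[C@H]2[C@H](OC(=O)/C=C(/C)CC)[C@@H]1O | target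

## Step count and risks

Total steps: 16. Longest linear sequence: 14 (steps 1–13 and 16).

Steps most likely to fail:

1. Step 9 (key step). The aluminium-complexed enal may isomerise from Z to E before it is attacked, or the C5 cation may lose a proton from the doubly allylic C6 after ring B has closed, so that the cascade stops before ring A forms. The fallback sets out from 11 and comes back at 17 and avoids the Z-enal. Copper-catalysed coupling of 11 with 2-(1,3-dioxolan-2-yl)ethylmagnesium bromide (Li2CuCl4, THF) should give the acetal F1, and mild acetal hydrolysis (PPTS, wet acetone) the saturated aldehyde F2. The same Me2AlCl/MeMgBr treatment, now an aldehyde-initiated cation–olefin bicyclization of the established saturated type, should give through the chlorosilyl ether F3 the saturated bicyclic alcohol F4. Dess–Martin oxidation to the ketone F5, kinetic deprotonation at the C8 methylene (LDA, TMSCl) to the silyl enol ether F6 and Saegusa oxidation (Pd(OAc)2, MeCN) should give the enone F7. Meerwein–Ponndorf–Verley reduction (Al(OiPr)3, iPrOH, reflux) under equilibrating conditions should then return the pseudo-equatorial 9α-alcohol 17, since the 9β epimer would be syn-axial to the C5 methyl.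

2. Step 13. The axial approach to C7 is shielded by the syn-axial C5 methyl, so the opening may be slow and attack at C8 or magnesium-halide opening of the epoxide may take over. The fallback sets out from 20 and comes back at 22. Lithium acetylide–ethylenediamine (DMSO, rt), a slim linear nucleophile, should open 20 trans-diaxially to the 7β-ethynyl triol F8. Zirconium-catalysed methylalumination of the terminal alkyne (excess AlMe3, Cp2ZrCl2 cat., CH2Cl2; then H2O) should convert the ethynyl group into isopropenyl and give 22.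

3. Step 4. The ene oxidation may also occur at the allylic CH2 of the cyclic vinylsilane, the alcohol may be over-oxidised to the enal, or the Si–O bond may be cleaved. The fallback sets out from 6 and comes back at 10 and oxidises before silicon is introduced. SeO2/t-BuOOH on 6 should give the (E)-diol F9, and pivaloyl chloride/pyridine at −20 °C should acylate the primary allylic hydroxyl selectively to the pivalate F10. Silylation with 7 (Et3N) to the hydrosilyl ether F11 and platinum-catalysed 5-exo-dig hydrosilylation should give the oxasilolane pivalate F12, and DIBAL-H (CH2Cl2, −78 °C) should release 10.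

## Further compounds

F1 | step 9 | (5R)-5-[(E)-6-(1,3-dioxolan-2-yl)-3-methylhex-2-en-1-yl]-2,2-diisopropyl-3-methylene-1,2-oxasilolane | O1CCOC1CCC/C(C)=C/C[C@@H]2CC(=C)[Si](C(C)C)(C(C)C)O2
F2 | step 9 | (E)-7-[(5R)-2,2-diisopropyl-3-methylene-1,2-oxasilolan-5-yl]-5-methylhept-5-enal | O=CCCC/C(C)=C/C[C@@H]1CC(=C)[Si](C(C)C)(C(C)C)O1
F3 | step 9 | 2α-[chloro(diisopropyl)silyloxy]-5β-methyl-4-methylene-10αH-decalin-9α-ol | C=C1C[C@H](O[Si](Cl)(C(C)C)C(C)C)C[C@H]2[C@H](O)CCC[C@]12C
F4 | step 9 | 2α-[diisopropyl(methyl)silyloxy]-5β-methyl-4-methylene-10αH-decalin-9α-ol | C=C1C[C@H](O[Si](C)(C(C)C)C(C)C)C[C@H]2[C@H](O)CCC[C@]12C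
F5 | step 9 | 2α-[diisopropyl(methyl)silyloxy]-5β-methyl-4-methylene-10αH-decalin-9-one | C=C1C[C@H](O[Si](C)(C(C)C)C(C)C)C[C@H]2C(=O)CCC[C@]12C
F6 | step 9 | 2α-[diisopropyl(methyl)silyloxy]-5β-methyl-4-methylene-9-(trimethylsilyloxy)-10αH-octal-8-ene | C=C1C[C@H](O[Si](C)(C(C)C)C(C)C)C[C@H]2C(O[Si](C)(C)C)=CCC[C@]12C
F7 | step 9 | 2α-[diisopropyl(methyl)silyloxy]-5β-methyl-4-methylene-10αH-octal-7-en-9-one | C=C1C[C@H](O[Si](C)(C(C)C)C(C)C)C[C@H]2C(=O)C=CC[C@]12C
F8 | step 13 | 7β-ethynyl-4β,5β-dimethyl-10αH-decalin-2α,8α,9α-triol | C#C[C@H]1C[C@]2(C)[C@@H](C)C[C@H](O)C[C@H]2[C@H](O)[C@@H]1O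
F9 | step 4 | (2E,5R)-2-methyloct-2-en-7-yne-1,5-diol | OC/C(C)=C/C[C@@H](O)CC#C
F10 | step 4 | (2E,5R)-5-hydroxy-2-methyloct-2-en-7-yn-1-yl pivalate | CC(C)(C)C(=O)OC/C(C)=C/C[C@@H](O)CC#C
F11 | step 4 | (2E,5R)-5-[(diisopropylsilyl)oxy]-2-methyloct-2-en-7-yn-1-yl pivalate | CC(C)(C)C(=O)OC/C(C)=C/C[C@@H](O[SiH](C(C)C)C(C)C)CC#C
F12 | step 4 | (E)-4-[(5R)-2,2-diisopropyl-3-methylene-1,2-oxasilolan-5-yl]-2-methylbut-2-en-1-yl pivalate | CC(C)(C)C(=O)OC/C(C)=C/C[C@@H]1CC(=C)[Si](C(C)C)(C(C)C)O1
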